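**Retrosynthetic overview**

1. Target 17 ⇒ ester 15: the 11‑OH/Δ6 enone is the singlet‑oxygen ene product of a 7(11)‑en‑8‑one; the (R)‑2‑methylbutanoate sits on the only secondary OH of diol 13.
2. C4 carbinol ⇒ exocyclic C4=C15 alkene (Markovnikov hydration) ⇒ C4 ketone (Wittig run under equilibrating conditions, which also funnels the epimerisable C3 and C5 centres to the trans‑decalin).
3. Ring B ⇒ formal [3+1+2] carbonylative annulation of cyclopropyl ketone 6 with CO and 3‑methylbuta‑1,2‑diene: C5–C6 and C8–C9 (and C7–C8) are made in one operation.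
4. Enabling feature: the C5–C9–C10 cyclopropane fused to ring A and conjugated with the C4 carbonyl is a masked 1,3‑dipole (C5 enol, C9 iodide); C10 is quaternary, so C9–metal and acyl–metal species carry no β‑hydrogen, and C10 relays every later stereocentre.
5. Ring order: ring A first (3‑methylcyclohex‑2‑enone; C10 set by CBS reduction and directed Simmons–Smith), then ring B in the key step.

Key step: step 5

Remark on descriptors: eudesmane numbering is used for the decalins (C10 carries the angular methyl C14, C4 carries C15, C7 carries C11 with C12 and C13). β is used only as a relative label for the face of C14, α for the opposite face; absolute configuration is that of the SMILES (target: 3S,4S,5R,10R and 2R in the acyl group).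
Assumption: 3‑methylbuta‑1,2‑diene (7) and (R)‑2‑methylbutanoic acid (14) are bought.

**Step 1**
Reactants: 1 3‑methylcyclohex‑2‑en‑1‑one
Product: 2 (R)‑3‑methylcyclohex‑2‑en‑1‑ol
Conditions: (S)‑2‑methyl‑CBS‑oxazaborolidine (10 mol%), BH3·SMe2, THF, −20 °C; MeOH
Reagents that add atoms: none
Why: Corey–Bakshi–Shibata reduction; the catalyst distinguishes the alkenyl (large) from the CH2 (small) flank of the carbonyl and should give the (R)‑carbinol by 1,2‑hydride delivery, the centre from which all others are relayed.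

**Step 2**
Reactants: 2 (R)‑3‑methylcyclohex‑2‑en‑1‑ol
Product: 3 (1S,2R,6R)‑6‑methylbicyclo[4.1.0]heptan‑2‑ol
Conditions: Et2Zn, CH2I2, CH2Cl2, 0 °C
Reagents that add atoms: diiodomethane, ICI
Why: hydroxyl‑directed Simmons–Smith cyclopropanation; the zinc alkoxide delivers CH2 to the alkene face syn to oxygen, which fixes the quaternary C10 and C5 relative to the carbinol.

**Step 3**
Reactants: 3 (1S,2R,6R)‑6‑methylbicyclo[4.1.0]heptan‑2‑ol
Product: 4 (1S,6R)‑6‑methylbicyclo[4.1.0]heptan‑2‑one
Conditions: nPr4N[RuO4] (5 mol%), N‑methylmorpholine N‑oxide, 4 Å MS, CH2Cl2, rt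
Reagents that add atoms: none
Why: Ley–Griffith oxidation of a secondary alcohol under neutral conditions, which should leave the cyclopropane and both ring‑fusion centres untouched.

**Step 4**
Reactants: 4 (1S,6R)‑6‑methylbicyclo[4.1.0]heptan‑2‑one
Product: 6 (1S,3S,6R)‑6‑methyl‑3‑(triisopropylsilyloxy)bicyclo[4.1.0]heptan‑2‑one, via triisopropylsilyl enol ether 5 (not isolated)
Conditions: LiN(SiMe3)2, iPr3SiOTf, THF, −78 °C; then mCPBA, NaHCO3, CH2Cl2, −20 to 0 °C
Reagents that add atoms: triisopropylsilyl trifluoromethanesulfonate, CC(C)[Si](OS(=O)(=O)C(F)(F)F)(C(C)C)C(C)C; 3‑chloroperbenzoic acid, OOC(=O)c1cccc(Cl)c1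
Why: Rubottom oxidation; the ketone can enolise only toward C3 (the other α‑carbon is the cyclopropane CH), the peracid should attack anti to the cyclopropane CH2 and 1,4‑silyl migration gives the α‑silyloxy ketone directly; the C3 configuration is not critical because step 6 re‑equilibrates it.

**Step 5**
Reactants: 6 (1S,3S,6R)‑6‑methyl‑3‑(triisopropylsilyloxy)bicyclo[4.1.0]heptan‑2‑one; 7 3‑methylbuta‑1,2‑diene
Product: 9 3β‑(triisopropylsilyloxy)‑15‑nor‑5β‑eudesm‑7(11)‑ene‑4,8‑dione (cis‑fused), via γ‑iodo enol silane 8 (not isolated)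
Conditions: Me3SiI (0.3 equiv), Pd(PPh3)4 (5 mol%), CO (10 atm), 7 (3 equiv), 2,6‑di‑tert‑butylpyridine (10 mol%), toluene, 450 nm LED, 40 °C
Reagents that add atoms: carbon monoxide, [C-]#[O+]
Why: Proposed new method: Me3SiI opens the cyclopropane of 6 at its CH2 carbon (C9; the exocyclic C5–C9 bond is the one aligned with the carbonyl π system) to the γ‑iodo enol silane 8, light‑assisted oxidative addition of the C9–I bond to zerovalent palladium and CO insertion give an acylpalladium iodide that cannot β‑eliminate (C10 is quaternary), the allene inserts with acyl transfer to its central carbon (C7–C8), and the C5 enol silane attacks the CH2 terminus (C6) of the 2‑acyl π‑allylpalladium, returning Me3SiI and zerovalent palladium. The closest known reaction types are the Me3SiI or MgI2 ring opening of cyclopropyl ketones in iodide‑relay annulations, the palladium/light carbonylation of unactivated alkyl iodides, the acylpalladium/allene/nucleophile cascade and the Tsuji–Trost allylation of enol silanes; their merger on one substrate is new. Ring B is the only ring closed, in a six‑membered closure at the allyl terminus C6 (C6 and C7 become ring atoms, C11 stays exocyclic); closure at the CMe2 terminus would need a new quaternary centre next to C5 and is disfavoured, as in other 1,1‑dimethylallyl palladium alkylations. No stereocentre has to be set here: C3 and C10 are carried through, and the new C5 centre, expected mainly cis‑fused because the tethered allyl unit reaches the enol π face on the side of C9, stays epimerisable next to the C4 ketone and is corrected in step 6. The step needs allene insertion to outrun O‑acylation of the enol (secured by a silyl rather than a metal enolate and by excess allene) and iodide attack at C9 rather than C10 (secured by the orbital alignment and by C10 being fully substituted).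

**Step 6**
Reactants: 9 3β‑(triisopropylsilyloxy)‑15‑nor‑5β‑eudesm‑7(11)‑ene‑4,8‑dione
Product: 11 3β‑(triisopropylsilyloxy)‑5α‑eudesma‑4(15),7(11)‑dien‑8‑one, via trans‑fused dione 10 (not isolated)
Conditions: Ph3PCH3Br, KOtBu (excess ylide), toluene, rt to 60 °C; NH4Cl (aq)
Reagents that add atoms: methyltriphenylphosphonium bromide, C[P+](c1ccccc1)(c1ccccc1)c1ccccc1.[Br-]
Why: Wittig methylenation under equilibrating conditions; the basic ylide epimerises both α‑carbons of the C4 ketone (C3 and C5) and, in line with the behaviour of angularly methylated 1‑decalones, the less hindered trans‑fused ketone 10 with equatorial 3β‑silyloxy group should be the one olefinated, so the C5 epimers converge on 5α‑H, while the C8 carbonyl, held as its dienolate and flanked by the tetrasubstituted C7 and the neopentyl C9, should stay untouched.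

**Step 7**
Reactants: 11 3β‑(triisopropylsilyloxy)‑5α‑eudesma‑4(15),7(11)‑dien‑8‑one
Product: 12 4α‑hydroxy‑3β‑(triisopropylsilyloxy)‑5α‑eudesm‑7(11)‑en‑8‑one
Conditions: Co(acac)2 (20 mol%), PhSiH3, O2 (1 atm), THF, rt
Reagents that add atoms: dioxygen, O=O
Why: Mukaiyama hydration; hydrogen‑atom transfer to the 1,1‑disubstituted alkene gives the tertiary C4 radical, which should capture O2 on the equatorial α face because the axial β face is blocked by the 1,3‑diaxial angular methyl, giving the 4α‑ol with 4β‑methyl, while the electron‑poor tetrasubstituted enone alkene should not react.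

**Step 8**
Reactants: 12 4α‑hydroxy‑3β‑(triisopropylsilyloxy)‑5α‑eudesm‑7(11)‑en‑8‑one
Product: 13 3β,4α‑dihydroxy‑5α‑eudesm‑7(11)‑en‑8‑one
Conditions: HF·pyridine, THF, 0 °C to rt
Reagents that add atoms: none
Why: fluoride‑mediated silyl ether cleavage; the tertiary alcohol and the enone should tolerate buffered HF, and no stereocentre is touched.

**Step 9**
Reactants: 13 3β,4α‑dihydroxy‑5α‑eudesm‑7(11)‑en‑8‑one; 14 (R)‑2‑methylbutanoic acid
Product: 15 4α‑hydroxy‑8‑oxo‑5α‑eudesm‑7(11)‑en‑3β‑yl (2R)‑2‑methylbutanoate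
Conditions: DCC, DMAP (10 mol%), CH2Cl2, 0 °C to rt
Reagents that add atoms: none
Why: Steglich esterification; only the secondary equatorial 3β‑OH should be acylated (the 4α‑OH is tertiary), and carbodiimide activation at low temperature should not epimerise the α‑centre of the acid.

**Step 10**
Reactants: 15 4α‑hydroxy‑8‑oxo‑5α‑eudesm‑7(11)‑en‑3β‑yl (2R)‑2‑methylbutanoate
Product: 17 4α,11‑dihydroxy‑8‑oxo‑5α‑eudesm‑6‑en‑3β‑yl (2R)‑2‑methylbutanoate (CNP0201989.1), via 11‑hydroperoxide 16 (not isolated)
Conditions: O2, tetraphenylporphyrin (1 mol%), visible light, CH2Cl2, 0 °C; then PPh3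
Reagents that add atoms: dioxygen, O=O
Why: Schenck ene reaction followed by phosphine reduction; in an α,β‑unsaturated ketone singlet oxygen should take the allylic hydrogen from the substituent geminal to the carbonyl (the axial C6–H), so oxygen goes to C11 and the double bond moves to C6=C7, with C3, C4, C5 and C10 not involved.

**Compound list**

1 | 3‑methylcyclohex‑2‑en‑1‑one | CC1=CC(=O)CCC1 | starting material
2 | (R)‑3‑methylcyclohex‑2‑en‑1‑ol | O[C@@H]1CCCC(C)=C1 | intermediate
3 | (1S,2R,6R)‑6‑methylbicyclo[4.1.0]heptan‑2‑ol | O[C@@H]1CCC[C@]2(C)C[C@H]12 | intermediate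
4 | (1S,6R)‑6‑methylbicyclo[4.1.0]heptan‑2‑one | O=C1CCC[C@]2(C)C[C@H]12 | intermediate
5 | (1S,6R)‑6‑methyl‑2‑(triisopropylsilyloxy)bicyclo[4.1.0]hept‑2‑ene | CC(C)[Si](C(C)C)(C(C)C)OC1=CCC[C@]2(C)C[C@H]12 | intermediate (not isolated)
6 | (1S,3S,6R)‑6‑methyl‑3‑(triisopropylsilyloxy)bicyclo[4.1.0]heptan‑2‑one | CC(C)[Si](C(C)C)(C(C)C)O[C@H]1CC[C@]2(C)C[C@@H]2C1=O | intermediate
7 | 3‑methylbuta‑1,2‑diene | C=C=C(C)C | starting material
8 | 3‑(iodomethyl)‑3‑methyl‑6‑(triisopropylsilyloxy)‑1‑(trimethylsilyloxy)cyclohex‑1‑ene (C3 and C10 as in 6) | CC(C)[Si](C(C)C)(C(C)C)O[C@H]1CC[C@](C)(CI)C=C1O[Si](C)(C)C | intermediate (not isolated)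
9 | 3β‑(triisopropylsilyloxy)‑15‑nor‑5β‑eudesm‑7(11)‑ene‑4,8‑dione (cis‑fused) | CC(C)[Si](C(C)C)(C(C)C)O[C@H]1CC[C@]2(C)CC(=O)C(=C(C)C)C[C@@H]2C1=O | intermediate
10 | 3β‑(triisopropylsilyloxy)‑15‑nor‑5α‑eudesm‑7(11)‑ene‑4,8‑dione (trans‑fused) | CC(C)[Si](C(C)C)(C(C)C)O[C@H]1CC[C@]2(C)CC(=O)C(=C(C)C)C[C@H]2C1=O | intermediate (not isolated)
11 | 3β‑(triisopropylsilyloxy)‑5α‑eudesma‑4(15),7(11)‑dien‑8‑one | CC(C)[Si](C(C)C)(C(C)C)O[C@H]1CC[C@]2(C)CC(=O)C(=C(C)C)C[C@H]2C1=C | intermediate
12 | 4α‑hydroxy‑3β‑(triisopropylsilyloxy)‑5α‑eudesm‑7(11)‑en‑8‑one | CC(C)[Si](C(C)C)(C(C)C)O[C@H]1CC[C@]2(C)CC(=O)C(=C(C)C)C[C@H]2[C@]1(C)O | intermediate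
13 | 3β,4α‑dihydroxy‑5α‑eudesm‑7(11)‑en‑8‑one | O[C@H]1CC[C@]2(C)CC(=O)C(=C(C)C)C[C@H]2[C@]1(C)O | intermediate
14 | (R)‑2‑methylbutanoic acid | CC[C@@H](C)C(=O)O | starting material
15 | 4α‑hydroxy‑8‑oxo‑5α‑eudesm‑7(11)‑en‑3β‑yl (2R)‑2‑methylbutanoate | CC[C@@H](C)C(=O)O[C@H]1CC[C@]2(C)CC(=O)C(=C(C)C)C[C@H]2[C@]1(C)O | intermediate
16 | 11‑hydroperoxy‑4α‑hydroxy‑8‑oxo‑5α‑eudesm‑6‑en‑3β‑yl (2R)‑2‑methylbutanoate | CC[C@@H](C)C(=O)O[C@H]1CC[C@]2(C)CC(=O)C(C(C)(C)OO)=C[C@H]2[C@]1(C)O | intermediate (not isolated)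
17 | (3S,4S,5R,10R)‑4,11‑dihydroxy‑8‑oxoeudesm‑6‑en‑3‑yl (2R)‑2‑methylbutanoate (CNP0201989.1) | CC[C@@H](C)C(=O)O[C@H]1CC[C@]2(C)CC(=O)C(C(C)(C)O)=C[C@H]2[C@]1(C)O | target

**Step count and risks**

Total steps: 10. Longest linear sequence: 10 steps (1 to 17); 7 and 14 enter as bought reagents.

Steps most likely to fail:

1. Step 5 (proposed new method). The palladium relay may stall: slow oxidative addition at the neopentyl‑type C9–I bond, re‑closure of the opened form to the cyclopropane, O‑acylation of the enol, or allene oligomerisation. The fallback sets out from 6 and uses known steps. PhSeSiMe3 with catalytic ZnI2 in CH2Cl2 should open the cyclopropane at C9 to the γ‑(phenylselanyl) enol silane F1. MeLi in THF releases the regiodefined lithium enolate, which is alkylated at C5 with 2‑(bromomethyl)‑3‑methylbut‑2‑enenitrile (from the Baylis–Hillman adduct of acrylonitrile and acetone with HBr) to give the seleno nitrile F2 as C5 epimers. Slow addition of Bu3SnH/AIBN in refluxing benzene generates the C9 radical, which closes 6‑exo onto the nitrile carbon; aqueous acid hydrolyses the imine to the diketone. The route is rejoined at 9 (accompanied by 10, both of which serve in step 6).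

2. Step 6. The cis‑fused ketone may be olefinated before it epimerises, or the ylide may engage the C8 carbonyl. The fallback sets out from 9 and separates the two events: NaOMe in MeOH equilibrates C3 and C5, trans‑fused 10 is separated and recovered 9 is recycled. Non‑basic Takai–Lombardo methylenation (Zn, CH2Br2, TiCl4, THF/CH2Cl2) of 10 then gives 11, where the route is rejoined. This fallback makes no new compound (F0).

3. Step 10. Hydrogen abstraction may occur from the C12/C13 methyls (oxygen ending on C7), or the electron‑poor alkene may react slowly and over‑oxidise. The fallback sets out from 13, before esterification. KN(SiMe3)2 (3.2 equiv, THF, −78 °C) followed by kinetic protonation with AcOH gives the deconjugated 7β‑isopropenyl ketone F3. Mukaiyama hydration (Co(acac)2, PhSiH3, O2) of the isopropenyl group gives the 11‑hydroxy ketone F4. Dehydrogenation with IBX (DMSO, 65 °C) can only proceed toward C6, because C10 carries no hydrogen, and gives the Δ6‑enone triol F5. Steglich esterification of its only secondary hydroxyl with 14 (DCC, DMAP) rejoins the route at 17.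

**Further compounds**

F1 | step 5 | 3‑methyl‑3‑[(phenylselanyl)methyl]‑6‑(triisopropylsilyloxy)‑1‑(trimethylsilyloxy)cyclohex‑1‑ene (C3 and C10 as in 6) | CC(C)[Si](C(C)C)(C(C)C)O[C@H]1CC[C@](C)(C[Se]c2ccccc2)C=C1O[Si](C)(C)C
F2 | step 5 | 2‑(2‑cyano‑3‑methylbut‑2‑en‑1‑yl)‑3‑methyl‑3‑[(phenylselanyl)methyl]‑6‑(triisopropylsilyloxy)cyclohexan‑1‑one (C5 epimers; C3 and C10 as in 6) | CC(C)[Si](C(C)C)(C(C)C)O[C@H]1CC[C@](C)(C[Se]c2ccccc2)C(CC(C#N)=C(C)C)C1=O
F0 | step 6 | none | none
F3 | step 10 | 3β,4α‑dihydroxy‑7β‑isopropenyl‑5α,7α‑H‑eudesm‑11‑en‑8‑one | O[C@H]1CC[C@]2(C)CC(=O)[C@@H](C(C)=C)C[C@H]2[C@]1(C)O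
F4 | step 10 | 3β,4α,11‑trihydroxy‑5α,7α‑H‑eudesman‑8‑one | O[C@H]1CC[C@]2(C)CC(=O)[C@@H](C(C)(C)O)C[C@H]2[C@]1(C)O
F5 | step 10 | 3β,4α,11‑trihydroxy‑5α‑eudesm‑6‑en‑8‑one | O[C@H]1CC[C@]2(C)CC(=O)C(C(C)(C)O)=C[C@H]2[C@]1(C)O
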